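**Plan**

- Retrosynthesis first removes the tert-butyl ester and the two ring A methyl ethers (O–C bonds), leaving depside diol 16.
- Ring A is then opened at the bond between its carboxyl-bearing carbon (C1) and its heptyl-bearing carbon (C2). This is possible because ring A is a resorcylate: acyl carbon on C1, heptyl on C2, oxygens on C4 and C6, which is the oxygen pattern of a folded 3,5,7-trioxotetradecanoyl chain.
- The resulting aryl triketo ester 14 is cut at the ester O–C(=O) bond into ring B phenol 6 and an acylketene from diketo-dioxinone 12. 12 is cut at two C–C(=O) bonds into dioxinone 9, acetyl chloride and octanoyl chloride. 6 is cut at a benzylic C–C bond and an aryl C–O bond back to 2-methoxy-6-methylbenzoic acid and 1-bromohexane.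
- Forward: ring B is purchased and decorated, the tetraketide chain is attached to its phenol oxygen, and ring A closes last on the preformed, still unhindered ester.
- Stereochemistry: the target has no stereocentre; the two formed transiently in the aldol adduct are erased on aromatisation.

Key step: step 8

Remark: chain numbering C1–C14 refers to the 3,5,7-trioxotetradecanoyl unit, C1 being the ester carbonyl. LiN(i-Pr)2 and LiN(SiMe3)2 are taken as commercial solutions.

**Route**

Step 1
Reactants: 1 2-methoxy-6-methylbenzoic acid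
Product: 2 tert-butyl 2-methoxy-6-methylbenzoate
Conditions: t-BuOC(=NH)CCl3 (2 equiv), BF3·OEt2 (cat.), CH2Cl2/cyclohexane, rt
Reagents that add atoms: tert-butyl 2,2,2-trichloroacetimidate, CC(C)(C)OC(=N)C(Cl)(Cl)Cl
Why: Acid-catalysed O-tert-butylation with the trichloroacetimidate alkylates the carboxyl oxygen through a tert-butyl cation, so the two ortho substituents that would block an acyl-substitution esterification do not interfere.

Step 2
Reactants: 2 tert-butyl 2-methoxy-6-methylbenzoate; 3 1-bromohexane
Product: 4 tert-butyl 2-heptyl-6-methoxybenzoate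
Conditions: LiN(i-Pr)2 (1.2 equiv), THF, −78 °C; then 3, DMPU, −78 °C → rt
Reagents that add atoms: none
Why: Lateral lithiation of an ortho-toluate gives an ester-conjugated benzylic anion that is alkylated by the primary bromide in an SN2 reaction, the bulky tert-butyl ester suppressing self-condensation.

Step 3
Reactants: 4 tert-butyl 2-heptyl-6-methoxybenzoate
Product: 6 tert-butyl 2-heptyl-4-hydroxy-6-methoxybenzoate, via aryl pinacol boronate 5 (not isolated)
Conditions: B2pin2, [Ir(OMe)(cod)]2 (1.5 mol %), 4,4'-di-tert-butyl-2,2'-bipyridine (3 mol %), THF, 80 °C; evaporate; then KHSO5 (as 2KHSO5·KHSO4·K2SO4), acetone/H2O, rt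
Reagents that add atoms: potassium peroxymonosulfate KHSO5, [K+].[O-]S(=O)(=O)OO (the phenol oxygen of 6); bis(pinacolato)diboron, CC1(C)OB(OC1(C)C)B1OC(C)(C)C(C)(C)O1 (the boryl group of 5 only)
Why: Sterically governed iridium-catalysed aromatic C–H borylation takes the only ring hydrogen without an ortho neighbour (C4, para to the ester), and peroxymonosulfate oxidation of the C–B bond (aryl shift from boron to oxygen) then gives the phenol in the same flask, a known one-pot borylation–oxidation.

Step 4
Reactants: 7 octanoyl chloride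
Product: 8 N-methoxy-N-methyloctanamide
Conditions: MeNHOMe·HCl, K2CO3, CH2Cl2/H2O, 0 °C → rt
Reagents that add atoms: N,O-dimethylhydroxylamine hydrochloride, CNOC.Cl
Why: Schotten–Baumann acylation of the hydroxylamine nitrogen by the acid chloride gives the Weinreb amide.

Step 5
Reactants: 9 2,2,6-trimethyl-4H-1,3-dioxin-4-one (2 equiv); 10 acetyl chloride (1 equiv)
Product: 11 2,2-dimethyl-6-(2-oxopropyl)-4H-1,3-dioxin-4-one
Conditions: LiN(SiMe3)2 (2 equiv), THF, −78 °C; then AcCl, −78 °C; aq. NH4Cl
Reagents that add atoms: none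
Why: γ-Acylation of the lithium dienolate of the dioxinone by an acid chloride (vinylogous Claisen-type condensation) is established for this heterocycle, the second equivalent of dienolate taking up the more acidic product.

Step 6
Reactants: 11 2,2-dimethyl-6-(2-oxopropyl)-4H-1,3-dioxin-4-one; 8 N-methoxy-N-methyloctanamide
Product: 12 6-(2,4-dioxoundecyl)-2,2-dimethyl-4H-1,3-dioxin-4-one
Conditions: LiN(i-Pr)2 (2.2 equiv), THF, −78 → −40 °C; then 8, −78 → −20 °C; 1 M HCl
Reagents that add atoms: none
Why: Dianion Claisen condensation, in which the more reactive terminal carbanion of the 1,3-dicarbonyl dianion adds to the Weinreb amide and the chelated tetrahedral adduct prevents over-addition, a known way to diketo-dioxinones.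

Step 7
Reactants: 12 6-(2,4-dioxoundecyl)-2,2-dimethyl-4H-1,3-dioxin-4-one; 6 tert-butyl 2-heptyl-4-hydroxy-6-methoxybenzoate (1.5 equiv, excess recoverable)
Product: 14 tert-butyl 2-heptyl-6-methoxy-4-[(3,5,7-trioxotetradecanoyl)oxy]benzoate, via acylketene 13 (not isolated)
Conditions: toluene, 110 °C, short reaction time, acetone distilled off; crude 14 taken on at once
Reagents that add atoms: none
Why: Thermal retro-[4+2] fragmentation of the dioxinone expels acetone and the acylketene is captured at its ketene carbon by the unhindered phenol of 6 (kept in excess to outrun internal enol capture), the standard dioxinone route to β-keto esters.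

Step 8
Reactants: 14 tert-butyl 2-heptyl-6-methoxy-4-[(3,5,7-trioxotetradecanoyl)oxy]benzoate
Product: 16 tert-butyl 2-heptyl-4-[(2-heptyl-4,6-dihydroxybenzoyl)oxy]-6-methoxybenzoate, via cyclic aldol adduct 15 (not isolated)
Conditions: Et3N (3 equiv), CH2Cl2, 0 °C → rt; then AcOH (excess), 40 °C
Reagents that add atoms: none
Why: Et3N enolises the C2 methylene, the most acidic site because it lies between the aryl ester and the C3 ketone, and this carbon adds to the C7 ketone in an intramolecular aldol reaction that forms the bond between ring A C1 and C2 (chain C2–C7); carbinol 15 then loses water under acetic acid and the C3 and C5 carbonyls enolise to the resorcinol. The closest known reaction type is the biomimetic aldol aromatisation of dioxinone-derived 3,5,7-triketo esters to resorcylates. Ring A closes in a 6-(enolendo)-exo-trig mode. No stereocentre remains, since the two formed in 15 are uncontrolled and are erased on aromatisation. The step needs carbon–carbon closure from C2 to C7 to win over attack of the C5 enol oxygen or of the C6 carbanion on the ester carbonyl, either of which would expel the ring B phenoxide (giving a 4-hydroxy-2-pyrone or an acylphloroglucinol). This should be secured by the higher acidity of C2, by C7 being the only ketone an enolate at C2 can reach through a six-membered transition state, and by a weak amine base in an aprotic, nucleophile-free medium at low temperature followed by only a weak acid, which also spares the tert-butyl ester.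

Step 9
Reactants: 16 tert-butyl 2-heptyl-4-[(2-heptyl-4,6-dihydroxybenzoyl)oxy]-6-methoxybenzoate
Product: 17 tert-butyl 2-heptyl-4-[(2-heptyl-4,6-dimethoxybenzoyl)oxy]-6-methoxybenzoate
Conditions: MeI (excess), K2CO3, acetone, 50 °C
Reagents that add atoms: iodomethane, CI
Why: Williamson O-methylation of both phenols, the hydrogen-bonded ortho hydroxyl reacting more slowly but going to completion with excess reagent, while no nucleophile able to cleave the now doubly ortho-substituted depside ester is present.

Step 10
Reactants: 17 tert-butyl 2-heptyl-4-[(2-heptyl-4,6-dimethoxybenzoyl)oxy]-6-methoxybenzoate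
Product: 18 2-heptyl-4-[(2-heptyl-4,6-dimethoxybenzoyl)oxy]-6-methoxybenzoic acid (CNP0300299.0)
Conditions: CF3CO2H/CH2Cl2 (1:4), Et3SiH (2 equiv), 0 °C → rt
Reagents that add atoms: none
Why: Acidolysis of the tert-butyl ester by alkyl–oxygen fission is insensitive to the flanking substituents and leaves the aryl ester and methyl ethers untouched, while Et3SiH reduces the tert-butyl cation before it can alkylate the electron-rich ring A.

**Compound list**

1 | 2-methoxy-6-methylbenzoic acid | Cc1cccc(OC)c1C(=O)O | starting material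
2 | tert-butyl 2-methoxy-6-methylbenzoate | Cc1cccc(OC)c1C(=O)OC(C)(C)C | intermediate
3 | 1-bromohexane | CCCCCCBr | starting material
4 | tert-butyl 2-heptyl-6-methoxybenzoate | CCCCCCCc1cccc(OC)c1C(=O)OC(C)(C)C | intermediate
5 | tert-butyl 2-heptyl-6-methoxy-4-(4,4,5,5-tetramethyl-1,3,2-dioxaborolan-2-yl)benzoate | CCCCCCCc1cc(B2OC(C)(C)C(C)(C)O2)cc(OC)c1C(=O)OC(C)(C)C | intermediate (not isolated)
6 | tert-butyl 2-heptyl-4-hydroxy-6-methoxybenzoate | CCCCCCCc1cc(O)cc(OC)c1C(=O)OC(C)(C)C | intermediate
7 | octanoyl chloride | CCCCCCCC(=O)Cl | starting material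
8 | N-methoxy-N-methyloctanamide | CCCCCCCC(=O)N(C)OC | intermediate
9 | 2,2,6-trimethyl-4H-1,3-dioxin-4-one | CC1=CC(=O)OC(C)(C)O1 | starting material
10 | acetyl chloride | CC(=O)Cl | starting material
11 | 2,2-dimethyl-6-(2-oxopropyl)-4H-1,3-dioxin-4-one | CC(=O)CC1=CC(=O)OC(C)(C)O1 | intermediate
12 | 6-(2,4-dioxoundecyl)-2,2-dimethyl-4H-1,3-dioxin-4-one | CCCCCCCC(=O)CC(=O)CC1=CC(=O)OC(C)(C)O1 | intermediate
13 | (3,5-dioxododecanoyl)ketene (3,5,7-trioxotetradec-1-en-1-one) | CCCCCCCC(=O)CC(=O)CC(=O)C=C=O | intermediate (not isolated)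
14 | tert-butyl 2-heptyl-6-methoxy-4-[(3,5,7-trioxotetradecanoyl)oxy]benzoate | CCCCCCCc1cc(OC(=O)CC(=O)CC(=O)CC(=O)CCCCCCC)cc(OC)c1C(=O)OC(C)(C)C | intermediate
15 | tert-butyl 2-heptyl-4-[(2-heptyl-2-hydroxy-4,6-dioxocyclohexane-1-carbonyl)oxy]-6-methoxybenzoate (racemic mixture of diastereomers) | CCCCCCCc1cc(OC(=O)C2C(=O)CC(=O)CC2(O)CCCCCCC)cc(OC)c1C(=O)OC(C)(C)C | intermediate (not isolated)
16 | tert-butyl 2-heptyl-4-[(2-heptyl-4,6-dihydroxybenzoyl)oxy]-6-methoxybenzoate | CCCCCCCc1cc(OC(=O)c2c(CCCCCCC)cc(O)cc2O)cc(OC)c1C(=O)OC(C)(C)C | intermediate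
17 | tert-butyl 2-heptyl-4-[(2-heptyl-4,6-dimethoxybenzoyl)oxy]-6-methoxybenzoate | CCCCCCCc1cc(OC(=O)c2c(CCCCCCC)cc(OC)cc2OC)cc(OC)c1C(=O)OC(C)(C)C | intermediate
18 | 2-heptyl-4-[(2-heptyl-4,6-dimethoxybenzoyl)oxy]-6-methoxybenzoic acid | CCCCCCCc1cc(OC(=O)c2c(CCCCCCC)cc(OC)cc2OC)cc(OC)c1C(=O)O | target

**Summary**

Total step count: 10. Longest linear sequence: 7 steps (1, 2, 3, 7, 8, 9, 10).

Steps most likely to fail:

1. Step 8. The aryl ester is an activated acyl donor. Closure through the C5 enol oxygen (lactonisation), Claisen-type closure from C6, or base-induced reversion to the acylketene may expel the ring B phenoxide faster than the aldol proceeds. The fallback sets out from 12 and returns at 17. It performs the same aldol aromatisation on an ester with a poor leaving group and makes the depside bond afterwards by conventional acylation. 12 is heated with benzyl alcohol in toluene to give benzyl 3,5,7-trioxotetradecanoate F1. This is cyclised with Et3N in CH2Cl2 to the carbinol benzyl 2-heptyl-2-hydroxy-4,6-dioxocyclohexane-1-carboxylate F2 and dehydrated with acid to benzyl 2-heptyl-4,6-dihydroxybenzoate F3. Methylation (MeI, K2CO3, acetone) should give benzyl 2-heptyl-4,6-dimethoxybenzoate F4. Hydrogenolysis (H2, Pd/C, palladium metal on carbon, EtOAc) should give 2-heptyl-4,6-dimethoxybenzoic acid F5. Oxalyl chloride with catalytic DMF should give 2-heptyl-4,6-dimethoxybenzoyl chloride F6, which acylates phenol 6 (Et3N, DMAP, CH2Cl2) to give 17.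

2. Step 7. Capture of the acylketene by its own C5 enol oxygen (pyrone formation) may outrun bimolecular addition of the weakly nucleophilic phenol. Prolonged heating may also revert the aryl β-keto ester to ketene and phenol. The fallback sets out from 12 (with 6) and returns at 17. It aromatises before the ester is made and transfers the acyl group from a ketene that has no internal enol. 12 is closed by its own aldol reaction with the acetonide retained (Et3N, CH2Cl2; then AcOH), through the carbinol 5-heptyl-5-hydroxy-2,2-dimethyl-5,6-dihydro-4H-1,3-benzodioxine-4,7(8H)-dione F7, to 5-heptyl-7-hydroxy-2,2-dimethyl-4H-1,3-benzodioxin-4-one F8. Methylation (MeI, K2CO3, acetone) should give 5-heptyl-7-methoxy-2,2-dimethyl-4H-1,3-benzodioxin-4-one F9. Irradiation at 300 nm in CH2Cl2 in the presence of 6 expels acetone to the quinoketene 3-heptyl-5-methoxy-2-(oxomethylidene)cyclohexa-3,5-dien-1-one F10. The phenol captures this to give tert-butyl 2-heptyl-4-[(2-heptyl-6-hydroxy-4-methoxybenzoyl)oxy]-6-methoxybenzoate F11. Methylation of the remaining hydroxyl (MeI, K2CO3) gives 17.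

3. Step 6. Proton transfer from the acidic product or from the α-position of the amide to the dianion, and attack of the amide base on the dioxinone carbonyl, may hold conversion low. The fallback sets out from 11 and returns at 12. It changes the oxidation level of the electrophile. The same dianion (LiN(i-Pr)2, THF, −78 °C) is added to octanal in an aldol addition, which is fast and free of the proton-transfer problem, to give racemic 6-(4-hydroxy-2-oxoundecyl)-2,2-dimethyl-4H-1,3-dioxin-4-one F12. The carbinol is then oxidised with Dess–Martin periodinane (CH2Cl2, rt) to 12.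

**Further compounds**

F1 | step 8 | benzyl 3,5,7-trioxotetradecanoate | CCCCCCCC(=O)CC(=O)CC(=O)CC(=O)OCc1ccccc1
F2 | step 8 | benzyl 2-heptyl-2-hydroxy-4,6-dioxocyclohexane-1-carboxylate (racemic mixture of diastereomers) | CCCCCCCC1(O)CC(=O)CC(=O)C1C(=O)OCc1ccccc1
F3 | step 8 | benzyl 2-heptyl-4,6-dihydroxybenzoate | CCCCCCCc1cc(O)cc(O)c1C(=O)OCc1ccccc1
F4 | step 8 | benzyl 2-heptyl-4,6-dimethoxybenzoate | CCCCCCCc1cc(OC)cc(OC)c1C(=O)OCc1ccccc1
F5 | step 8 | 2-heptyl-4,6-dimethoxybenzoic acid | CCCCCCCc1cc(OC)cc(OC)c1C(=O)O
F6 | step 8 | 2-heptyl-4,6-dimethoxybenzoyl chloride | CCCCCCCc1cc(OC)cc(OC)c1C(=O)Cl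
F7 | step 7 | 5-heptyl-5-hydroxy-2,2-dimethyl-5,6-dihydro-4H-1,3-benzodioxine-4,7(8H)-dione (racemic) | CCCCCCCC1(O)CC(=O)CC2=C1C(=O)OC(C)(C)O2
F8 | step 7 | 5-heptyl-7-hydroxy-2,2-dimethyl-4H-1,3-benzodioxin-4-one | CCCCCCCc1cc(O)cc2OC(C)(C)OC(=O)c12
F9 | step 7 | 5-heptyl-7-methoxy-2,2-dimethyl-4H-1,3-benzodioxin-4-one | CCCCCCCc1cc(OC)cc2OC(C)(C)OC(=O)c12
F10 | step 7 | 3-heptyl-5-methoxy-2-(oxomethylidene)cyclohexa-3,5-dien-1-one | O=C=C1C(=O)C=C(OC)C=C1CCCCCCC
F11 | step 7 | tert-butyl 2-heptyl-4-[(2-heptyl-6-hydroxy-4-methoxybenzoyl)oxy]-6-methoxybenzoate | CCCCCCCc1cc(OC(=O)c2c(CCCCCCC)cc(OC)cc2O)cc(OC)c1C(=O)OC(C)(C)C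
F12 | step 6 | 6-(4-hydroxy-2-oxoundecyl)-2,2-dimethyl-4H-1,3-dioxin-4-one (racemic) | CCCCCCCC(O)CC(=O)CC1=CC(=O)OC(C)(C)O1
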